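Time counts in these flasks for about as long as the free catalyst lives. It joins left-handed substrate to coupling partner; right-handed substrate contributes by turning into left-handed substrate, since the autumn run's 86.2% of left-handed product is more than the left-handed charge holds.

| setting | midnight | autumn | noon | cedar | maple | elm | ash | oak |
|---|---|---|---|---|---|---|---|---|
| left-handed substrate | 0.050 M | 0.050 M | 0.050 M | 0.050 M | 0.050 M | 0.050 M | 0.050 M | 0.050 M |
| right-handed substrate | 0.050 M | 0.050 M | 0.050 M | 0.050 M | 0.050 M | 0.050 M | 0.050 M | 0.050 M |
| coupling partner | 0.19 M | 0.41 M | 0.10 M | 0.200 M | 0.400 M | 0.100 M | 0.100 M | 0.150 M |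
| free catalyst | 9.5 mM | 9.5 mM | 17 mM | 5.0 mM | 30 mM | 40 mM | 9.5 mM | 20 mM |
| remark | run made earlier | run made earlier | run made earlier |  |  |  |  |  |
| time |  |  |  | 25 h | 25 h | 25 h | 25 h | 25 h |

| run | time / h | left-handed product / % | left-handed substrate / % |
|---|---|---|---|
| midnight | 2.50 | 60.4 | 7.5 |
| midnight | 5.00 | 70.5 | 8.0 |
| midnight | 8.00 | 75.2 | 8.5 |
| midnight | 10.0 | 76.5 | 8.5 |
| midnight | 12.0 | 78.4 | 9.1 |
| autumn | 1.00 | 56.4 | 2.5 |
| autumn | 3.00 | 70.2 | 3.3 |
| autumn | 6.00 | 80.4 | 3.9 |
| autumn | 8.00 | 83.2 | 3.0 |
| autumn | 12.0 | 86.2 | 3.5 |
| noon | 1.00 | 41.2 | 13.6 |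
| noon | 3.00 | 57.6 | 11.1 |
| noon | 6.00 | 66.7 | 12.1 |
| noon | 8.00 | 68.4 | 12.5 |
| noon | 12.0 | 70.3 | 13.3 |

(each reading ± 0.5 percentage points)

- all flasks from highest to lowest amount of left-handed product, in percent of the left-handed substrate and right-handed substrate together charged, at 25 h (cedar / maple / elm / ash / oak)
- the amount of left-handed product, in percent of the left-handed substrate and right-handed substrate together charged of the flask you put first, at 25 h
- the amount of left-handed product, in percent of the left-handed substrate and right-handed substrate together charged of the flask you put last, at 25 h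

1. Take the coupling frequency as product gained per hour over [left-handed substrate]. In the autumn run, with partner in excess, it reads 2.38 h⁻¹ around 2.00 h and 0.406 h⁻¹ around 7.00 h.

2. That fall gives a catalyst lifetime, as read, of 2.83 h.

3. Carried back to the charge, with partner used one for one with product, the same frequency gives a pseudo-first-order coupling time of 0.175 h.

4. The count, lifetime over coupling time, is 16.1 for autumn and scales with [coupling partner] × [free catalyst]: maple 49.7, elm 16.6, oak 12.4, cedar 4.14, ash 3.94.

5. Noon and midnight have counts of 7.04 and 7.48, yet noon, charged with partner equal to substrate, ends lower. So ash falls below cedar, and elm below oak, the shakiest step.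

6. Ash shares noon's [coupling partner] at a smaller count, so its yield is reckoned here to stand below noon's last reading of 70.3%. Maple's count lies beyond every run, so no reading brackets its yield.

The forecast gave maple > oak > elm > cedar > ash, with 93% (89% to 96%) and 62% (57% to 67%), holding that “the catalyst dies with a lifetime of about 3 h”.

The flasks give maple > oak > elm > cedar > ash, from 85.2% to 61.5%.

    left-handed substrate ⇌ right-handed substrate (k = 0.260 h⁻¹)
    free catalyst → spent catalyst B (k = 1.80 × 10⁻⁴ h⁻¹)
    coupling partner + free catalyst + right-handed substrate → free catalyst + right-handed product (k = 17.0 M⁻² h⁻¹)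
    free catalyst → spent catalyst A (k = 0.320 h⁻¹)
    coupling partner + free catalyst + left-handed substrate → free catalyst + left-handed product (k = 1500 M⁻² h⁻¹)

In ash, the lifetime of free catalyst against spent catalyst A is 3.12 h, and the coupling time at the charge is 0.702 h, a count of 4.45. Left ten times as long, ash shows 61.5% of left-handed product. Its neighbour with 5.70 mM of free catalyst has a count of 2.67 and ends with 51.8% of left-handed product, keeping 47% of its left-handed substrate.

The readings were computed from invented constants, and the scatter is random.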